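**Retrosynthetic overview**

1. Tenellic acid B (19) ⇐ desilylation and lactone hydrolysis of depsidone 17. The strategy rests on one feature: the ring A C1 carboxyl and the ring B C2' hydroxyl both stand ortho to the diaryl ether oxygen (C6–O–C1'), so they can be joined as the seven-membered lactone of a dibenzo[b,e][1,4]dioxepin-11-one.
2. 17 ⇐ bromo acid 16 by copper-catalysed intramolecular O-arylation of the carboxylate (C2'–O bond). This lactone is the only ring built (both benzene rings are bought), and it is opened again one step later.
3. 16 ⇐ SNAr of salicylic acid 11 on fluoroaldehyde 15 (ether C6–O–C1'); 15 ⇐ ortho-lithiation/formylation of 3-bromo-4-fluorotoluene 12.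
4. 11 ⇐ directed ortho-metalation/carboxylation between the OMe and OMOM groups of 7, then removal of the MOM group without protic acid.
5. 7 ⇐ asymmetric 2-methylallylboration of aldehyde 2 (sets the S carbinol), alkene hydrogenation and silylation; 2 ⇐ 4-hydroxy-2-methoxybenzaldehyde 1.

Key step: step 9

Assumption: the carbinol of the target is S (O > aryl > CH2 > H), and the known sense of induction of binaphthyl phosphoric acid catalysed allylboration of aryl aldehydes (R-acid to the Re face) is taken to hold for aldehyde 2 and the 2-methylallyl boronate, so the S-acid is specified. Ring A is numbered C1 (carboxyl) to C6 (ether oxygen), ring B C1' (ether oxygen) to C6' (formyl).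

Step 1
Reactants: 1 4-hydroxy-2-methoxybenzaldehyde
Product: 2 2-methoxy-4-(methoxymethoxy)benzaldehyde
Conditions: MOMCl, i-Pr2NEt, CH2Cl2, 0 °C to rt
Reagents that add atoms: chloromethyl methyl ether, COCCl
Why: O-alkylation of the only acidic hydroxyl (Williamson-type acetal ether formation) should give the MOM ether, which later serves as the ortho-directing group.

Step 2
Reactants: 2 2-methoxy-4-(methoxymethoxy)benzaldehyde; 3 2-methylallylboronic acid pinacol ester
Product: 5 (S)-1-[2-methoxy-4-(methoxymethoxy)phenyl]-3-methylbut-3-en-1-ol, via pinacol borate ester 4 (not isolated)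
Conditions: (S)-TRIP [(S)-3,3'-bis(2,4,6-triisopropylphenyl)-1,1'-binaphthyl-2,2'-diyl hydrogen phosphate] (5 mol%), 4 Å MS, toluene, −30 to 0 °C; aq. NaHCO3
Reagents that add atoms: none
Why: Chiral phosphoric acid catalysed allylboration of an aldehyde, in which the acid protonates a pinacol oxygen and its phosphoryl oxygen holds the formyl hydrogen, so the 2-methylallyl group should be delivered through a closed chair transition state to the Si face of 2 under the S-acid and set the S carbinol, the only stereocentre of the target (configuration to be checked by MTPA ester analysis).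

Step 3
Reactants: 5 (S)-1-[2-methoxy-4-(methoxymethoxy)phenyl]-3-methylbut-3-en-1-ol
Product: 6 (S)-1-[2-methoxy-4-(methoxymethoxy)phenyl]-3-methylbutan-1-ol
Conditions: H2 (4 atm), RhCl(PPh3)3 (5 mol%), toluene/EtOH, rt
Reagents that add atoms: none
Why: Homogeneous hydrogenation of the 1,1-disubstituted alkene with the rhodium phosphine catalyst should saturate the side chain without hydrogenolysis of the electron-rich benzylic C–O bond, which a heterogeneous palladium catalyst could cleave.

Step 4
Reactants: 6 (S)-1-[2-methoxy-4-(methoxymethoxy)phenyl]-3-methylbutan-1-ol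
Product: 7 triisopropyl{(S)-1-[2-methoxy-4-(methoxymethoxy)phenyl]-3-methylbutoxy}silane
Conditions: TIPSOTf (1.2 equiv), 2,6-lutidine, CH2Cl2, −78 to −20 °C
Reagents that add atoms: triisopropylsilyl trifluoromethanesulfonate, CC(C)[Si](OS(=O)(=O)C(F)(F)F)(C(C)C)C(C)C
Why: Silylation of the hindered secondary alcohol with a silyl triflate and a pyridine base should be much faster than any attack on the MOM acetal and gives an ether that withstands butyllithium, carbonate and hydroxide.

Step 5
Reactants: 7 triisopropyl{(S)-1-[2-methoxy-4-(methoxymethoxy)phenyl]-3-methylbutoxy}silane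
Product: 9 2-methoxy-6-(methoxymethoxy)-3-[(S)-3-methyl-1-(triisopropylsilyloxy)butyl]benzoic acid, via aryllithium 8 (not isolated)
Conditions: n-BuLi, TMEDA, THF, −78 to 0 °C; CO2, −78 °C to rt; aq. NH4Cl, then citric acid to pH 4
Reagents that add atoms: carbon dioxide, O=C=O
Why: Directed ortho-metalation should occur at the ring hydrogen between OMe and OMOM, which is acidified by both oxygens and reached by lithium chelated on the acetal, and carboxylation of the aryllithium then places the carboxyl at ring A C1; the lithiated carbon is meta to the side chain, so no silyl migration is possible.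

Step 6
Reactants: 9 2-methoxy-6-(methoxymethoxy)-3-[(S)-3-methyl-1-(triisopropylsilyloxy)butyl]benzoic acid
Product: 11 6-hydroxy-2-methoxy-3-[(S)-3-methyl-1-(triisopropylsilyloxy)butyl]benzoic acid, via bis(trimethylsilyl) derivative 10 (not isolated)
Conditions: TMSOTf (4 equiv), 2,2'-bipyridyl (6 equiv), MeCN, 0 °C to rt; then H2O, rt
Reagents that add atoms: none
Why: Silyl triflate/2,2'-bipyridyl cleavage of an aryl methoxymethyl ether should pass the methoxymethyl unit to bipyridyl as a pyridinium salt and leave the aryl oxygen as a trimethylsilyl ether that hydrolyses with the silyl ester on adding water; the medium stays buffered, so the benzylic silyl ether, which is ortho and para to ring oxygens and could ionise and racemise in protic acid, should survive.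

Step 7
Reactants: 12 3-bromo-4-fluorotoluene
Product: 15 3-bromo-2-fluoro-5-methylbenzaldehyde, via aryllithium 13 (not isolated), via lithium hemiaminal alkoxide 14 (not isolated)
Conditions: LiN(i-Pr)2, THF, −78 °C; DMF, −78 °C; aq. NH4Cl
Reagents that add atoms: N,N-dimethylformamide, CN(C)C=O
Why: Ortho-lithiation/formylation, in which the lithium amide should remove the most acidic ring hydrogen (ortho to fluorine, not next to bromine) at −78 °C without bromine–lithium exchange or aryne formation, and DMF traps the aryllithium as the aldehyde.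

Step 8
Reactants: 11 6-hydroxy-2-methoxy-3-[(S)-3-methyl-1-(triisopropylsilyloxy)butyl]benzoic acid; 15 3-bromo-2-fluoro-5-methylbenzaldehyde
Product: 16 6-(2-bromo-6-formyl-4-methylphenoxy)-2-methoxy-3-[(S)-3-methyl-1-(triisopropylsilyloxy)butyl]benzoic acid
Conditions: K2CO3 (3 equiv), DMSO, 90 °C; then aq. citric acid to pH 4
Reagents that add atoms: none
Why: Nucleophilic aromatic substitution (addition–elimination) in which the phenoxide of the dianion of 11, far more nucleophilic than its carboxylate, should displace the fluoride activated by the ortho formyl group, while the bromide is neither activated nor a comparable leaving group in this mechanism.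

Step 9
Reactants: 16 6-(2-bromo-6-formyl-4-methylphenoxy)-2-methoxy-3-[(S)-3-methyl-1-(triisopropylsilyloxy)butyl]benzoic acid
Product: 17 1-methoxy-8-methyl-2-[(S)-3-methyl-1-(triisopropylsilyloxy)butyl]-11-oxo-11H-dibenzo[b,e][1,4]dioxepine-6-carbaldehyde
Conditions: CuI (20 mol%), 1,10-phenanthroline (40 mol%), Cs2CO3 (2 equiv), 4 Å MS, 1,4-dioxane (0.01 M), 100 °C, argon
Reagents that add atoms: none
Why: The cesium carboxylate of 16 should bind monovalent copper carrying 1,10-phenanthroline, the ring B C2'–Br bond should add oxidatively to give a trivalent aryl copper carboxylate held in an eight-membered chelate, and C(aryl)–O reductive elimination should release lactone 17 and return monovalent copper. The closest known reaction type is the Ullmann-type copper-catalysed O-arylation of carboxylates by aryl halides, established intramolecularly for six-membered benzolactones from 2'-halobiaryl-2-carboxylic acids; here the same bond formation is asked to close a ring one atom larger. The single ring formed is the seven-membered lactone (C1 carbonyl carbon, ester oxygen, C2', C1', ether oxygen, C6, C1), closed by attack of the carboxylate oxygen on ring B C2' while the diaryl ether holds nucleophile and bromide in an ortho,ortho' relationship. No stereocentre is created, and the silylated carbinol is remote and not epimerisable under carbonate. The step needs intramolecular C–O coupling to win over protodebromination, copper-promoted decarboxylation and intermolecular ester formation; preorganisation, high dilution, a temperature not above 100 °C and exclusion of water and oxygen should secure this. The aldehyde has no alpha hydrogen and the carbinol is capped, so neither offers a competing nucleophile or an enolisation pathway.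

Step 10
Reactants: 17 1-methoxy-8-methyl-2-[(S)-3-methyl-1-(triisopropylsilyloxy)butyl]-11-oxo-11H-dibenzo[b,e][1,4]dioxepine-6-carbaldehyde
Product: 18 6-(2-formyl-6-hydroxy-4-methylphenoxy)-2-methoxy-3-[(S)-3-methyl-1-(triisopropylsilyloxy)butyl]benzoic acid
Conditions: LiOH·H2O (3 equiv), THF/H2O, 0 °C to rt; then 0.5 M aq. HCl to pH 3–4, 0 °C
Reagents that add atoms: lithium hydroxide, [Li+].[OH-]
Why: Saponification of the strained aryl ester, in which hydroxide adds to the lactone carbonyl and the ring B phenoxide leaves, should free the C1 acid and the C2' phenol together under conditions mild enough for the silyl ether and the non-enolisable aldehyde.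

Step 11
Reactants: 18 6-(2-formyl-6-hydroxy-4-methylphenoxy)-2-methoxy-3-[(S)-3-methyl-1-(triisopropylsilyloxy)butyl]benzoic acid
Product: 19 tenellic acid B
Conditions: Bu4NF (4 equiv), AcOH (2 equiv), THF, 0 °C to rt
Reagents that add atoms: none
Why: Fluoride-mediated cleavage of the silyl ether, driven by Si–F bond formation, should release the carbinol without acid, so the benzylic C–O bond is not ionised and the S configuration is kept.

**Compound list**

1 | 4-hydroxy-2-methoxybenzaldehyde | COc1cc(O)ccc1C=O | starting material
2 | 2-methoxy-4-(methoxymethoxy)benzaldehyde | COCOc1ccc(C=O)c(OC)c1 | intermediate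
3 | 2-methylallylboronic acid pinacol ester | CC(=C)CB1OC(C)(C)C(C)(C)O1 | starting material
4 | 2-{(S)-1-[2-methoxy-4-(methoxymethoxy)phenyl]-3-methylbut-3-enyloxy}-4,4,5,5-tetramethyl-1,3,2-dioxaborolane | COCOc1ccc([C@@H](OB2OC(C)(C)C(C)(C)O2)CC(C)=C)c(OC)c1 | intermediate
5 | (S)-1-[2-methoxy-4-(methoxymethoxy)phenyl]-3-methylbut-3-en-1-ol | COCOc1ccc([C@@H](O)CC(C)=C)c(OC)c1 | intermediate
6 | (S)-1-[2-methoxy-4-(methoxymethoxy)phenyl]-3-methylbutan-1-ol | COCOc1ccc([C@@H](O)CC(C)C)c(OC)c1 | intermediate
7 | triisopropyl{(S)-1-[2-methoxy-4-(methoxymethoxy)phenyl]-3-methylbutoxy}silane | COCOc1ccc([C@@H](O[Si](C(C)C)(C(C)C)C(C)C)CC(C)C)c(OC)c1 | intermediate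
8 | {2-methoxy-6-(methoxymethoxy)-3-[(S)-3-methyl-1-(triisopropylsilyloxy)butyl]phenyl}lithium | COCOc1ccc([C@@H](O[Si](C(C)C)(C(C)C)C(C)C)CC(C)C)c(OC)c1[Li] | intermediate
9 | 2-methoxy-6-(methoxymethoxy)-3-[(S)-3-methyl-1-(triisopropylsilyloxy)butyl]benzoic acid | COCOc1ccc([C@@H](O[Si](C(C)C)(C(C)C)C(C)C)CC(C)C)c(OC)c1C(=O)O | intermediate
10 | trimethylsilyl 2-methoxy-3-[(S)-3-methyl-1-(triisopropylsilyloxy)butyl]-6-(trimethylsilyloxy)benzoate | COc1c([C@@H](O[Si](C(C)C)(C(C)C)C(C)C)CC(C)C)ccc(O[Si](C)(C)C)c1C(=O)O[Si](C)(C)C | intermediate
11 | 6-hydroxy-2-methoxy-3-[(S)-3-methyl-1-(triisopropylsilyloxy)butyl]benzoic acid | COc1c([C@@H](O[Si](C(C)C)(C(C)C)C(C)C)CC(C)C)ccc(O)c1C(=O)O | intermediate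
12 | 3-bromo-4-fluorotoluene | Cc1ccc(F)c(Br)c1 | starting material
13 | (3-bromo-2-fluoro-5-methylphenyl)lithium | Cc1cc(Br)c(F)c([Li])c1 | intermediate
14 | lithium (3-bromo-2-fluoro-5-methylphenyl)(dimethylamino)methanolate | Cc1cc(Br)c(F)c(C(O[Li])N(C)C)c1 | intermediate
15 | 3-bromo-2-fluoro-5-methylbenzaldehyde | Cc1cc(Br)c(F)c(C=O)c1 | intermediate
16 | 6-(2-bromo-6-formyl-4-methylphenoxy)-2-methoxy-3-[(S)-3-methyl-1-(triisopropylsilyloxy)butyl]benzoic acid | COc1c([C@@H](O[Si](C(C)C)(C(C)C)C(C)C)CC(C)C)ccc(Oc2c(Br)cc(C)cc2C=O)c1C(=O)O | intermediate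
17 | 1-methoxy-8-methyl-2-[(S)-3-methyl-1-(triisopropylsilyloxy)butyl]-11-oxo-11H-dibenzo[b,e][1,4]dioxepine-6-carbaldehyde | COc1c([C@@H](O[Si](C(C)C)(C(C)C)C(C)C)CC(C)C)ccc2c1C(=O)Oc1cc(C)cc(C=O)c1O2 | intermediate
18 | 6-(2-formyl-6-hydroxy-4-methylphenoxy)-2-methoxy-3-[(S)-3-methyl-1-(triisopropylsilyloxy)butyl]benzoic acid | COc1c([C@@H](O[Si](C(C)C)(C(C)C)C(C)C)CC(C)C)ccc(Oc2c(O)cc(C)cc2C=O)c1C(=O)O | intermediate
19 | tenellic acid B, 6-(2-formyl-6-hydroxy-4-methylphenoxy)-3-[(S)-1-hydroxy-3-methylbutyl]-2-methoxybenzoic acid | COc1c([C@@H](O)CC(C)C)ccc(Oc2c(O)cc(C)cc2C=O)c1C(=O)O | target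

**Step count**

Total step count: 11. Longest linear sequence: 10 steps (steps 1–6 and 8–11); step 7 is a one-step side branch.

**Steps most likely to fail**

Step 9 (copper-catalysed lactone closure). The C2'–Br bond may be reduced instead of coupled, the 2,6-dioxygenated benzoate may lose CO2 under copper on heating, or esters may form between molecules instead of within one. The fallback gives up the ring closure and brings the C2' oxygen in from outside. It sets out from 16: Miyaura borylation (PdCl2(dppf), bis(pinacolato)diboron, KOAc, 1,4-dioxane, 85 °C) should turn the C2' bromide into the pinacol boronate F1. Oxidation of the C–B bond with trimethylamine N-oxide (THF, rt to 50 °C, a reagent that leaves aldehydes alone; aryl shift from boron to oxygen) and work-up at pH 4 should give the phenol acid. The route is rejoined at 18; lactone 17 is not made.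

Step 8 (diaryl ether formation). Substitution at a fluoride flanked by two ortho groups by a hindered, internally hydrogen-bonded salicylate may be slow, which leaves time for decarboxylation of the electron-rich benzoate or for attack through the carboxylate oxygen. The fallback masks the carboxyl so that a single phenoxide is the nucleophile. It sets out from 11: allyl bromide with KHCO3 in DMF at rt should alkylate only the carboxylate and give the allyl ester F2. SNAr of F2 with 15 (Cs2CO3, DMF, 80 °C) should give the allyl ester diaryl ether F3. Deallylation with Pd(PPh3)4 (5 mol%) and sodium 4-methylbenzenesulfinate in THF/MeOH at rt, a scavenger that does not condense with the aldehyde and a temperature at which the aryl bromide should stay intact, returns the free acid. The route is rejoined at 16.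

Step 2 (asymmetric 2-methylallylboration). Facial discrimination may be incomplete with an electron-rich, ortho-substituted aldehyde, and uncatalysed background addition may set in if the temperature has to be raised. The fallback sets the stereocentre by reagent-controlled ketone reduction. It sets out from 2: i-BuMgBr in THF at 0 °C should give the racemic alcohol F4, and oxidation with Dess–Martin periodinane in CH2Cl2 the aryl isobutyl ketone F5. Corey–Bakshi–Shibata reduction with (R)-2-methyl-CBS-oxazaborolidine (10 mol%) and BH3·SMe2 in THF at −20 °C should deliver hydride so as to give the S alcohol (aryl as the large group). The route is rejoined at 6; compounds 4 and 5 and step 3 are bypassed.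

**Further compounds**

F1 | step 9 | 6-[2-formyl-4-methyl-6-(4,4,5,5-tetramethyl-1,3,2-dioxaborolan-2-yl)phenoxy]-2-methoxy-3-[(S)-3-methyl-1-(triisopropylsilyloxy)butyl]benzoic acid | COc1c([C@@H](O[Si](C(C)C)(C(C)C)C(C)C)CC(C)C)ccc(Oc2c(B3OC(C)(C)C(C)(C)O3)cc(C)cc2C=O)c1C(=O)O
F2 | step 8 | allyl 6-hydroxy-2-methoxy-3-[(S)-3-methyl-1-(triisopropylsilyloxy)butyl]benzoate | COc1c([C@@H](O[Si](C(C)C)(C(C)C)C(C)C)CC(C)C)ccc(O)c1C(=O)OCC=C
F3 | step 8 | allyl 6-(2-bromo-6-formyl-4-methylphenoxy)-2-methoxy-3-[(S)-3-methyl-1-(triisopropylsilyloxy)butyl]benzoate | COc1c([C@@H](O[Si](C(C)C)(C(C)C)C(C)C)CC(C)C)ccc(Oc2c(Br)cc(C)cc2C=O)c1C(=O)OCC=C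
F4 | step 2 | racemic 1-[2-methoxy-4-(methoxymethoxy)phenyl]-3-methylbutan-1-ol | COCOc1ccc(C(O)CC(C)C)c(OC)c1
F5 | step 2 | 1-[2-methoxy-4-(methoxymethoxy)phenyl]-3-methylbutan-1-one | COCOc1ccc(C(=O)CC(C)C)c(OC)c1
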